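**Plan**

1. Locants follow iridal numbering: C1 formyl carbon, C2 exocyclic alkene carbon, C3–C5 acyloxypropyl chain (O on C3), ring C6 (CH)–C7 (alkene carbon)–C8–C9–C10 (C–OH)–C11 (quaternary), side chain C12–C24 with C16 the carbinol.
2. Retrosynthesis: the 10-OH/C7=C2–CHO pair is read as the retro-oxa-Michael form of a C7–O–C10 ether, so the ring becomes a 7-oxabicyclo[2.2.1]heptane, i.e. the reduced Diels–Alder adduct of a 2,5-disubstituted furan (C7–C10) and an (E)-2-methylenoyl unit (C11=C6). Cuts, in order: 16-O-silyl, C7–O (as C2=C7), C13–C14, then C6–C7 with C10–C11, then the acyl C–S bond.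
3. Enabling feature: C7 and C10 are para in the six-membered ring and carry an alkylidene with a β-formyl group and a tertiary hydroxyl. The C10 methyl and C12 flank the C10–C11 bond, so a CH2–S–C(=O) tether (a thiolactone ring absent from the target) can hold diene and dienophile and is later reduced to that methyl and C12.
4. Forward: furan fragment A and acid fragment B give an S-furfuryl thioester; one intramolecular furan Diels–Alder reaction closes ring C6–C11, the oxygen bridge and the thiolactone; Raney Ni, C12 aldehyde, vinyl, B-alkyl Suzuki coupling with vinyl iodide fragment C (C14–C24); then C1 aldehyde, bridge opening to enal and 10-OH, desilylation.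
5. Stereochemistry: C6/C10/C11 relative configuration from the exo-constrained tether and the E dienophile. Absolute configuration from a traceless (R)-C2 centre (Evans alkylation): it makes the two facial adducts separable diastereomers and vanishes when C2 becomes sp2. C16 from CBS reduction; 14E from carboalumination, 18E from geranyl chloride, 2Z from the elimination.

Key step: step 11

**Fragment A (furan)**

Step 1
Reactants: 1 2-(furan-2-yl)acetic acid; 2 (S)-4-benzyloxazolidin-2-one
Product: 3 (S)-4-benzyl-3-[2-(furan-2-yl)acetyl]oxazolidin-2-one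
Conditions: DCC, DMAP (cat.), CH2Cl2, 0 → 25 °C
Reagents that add atoms: none
Why: Carbodiimide-mediated N-acylation of the oxazolidinone (Steglich-type coupling) attaches the auxiliary without forming a stereocentre.

Step 2
Reactants: 3 (S)-4-benzyl-3-[2-(furan-2-yl)acetyl]oxazolidin-2-one
Product: 5 (S)-4-benzyl-3-[(S)-2-(furan-2-yl)propanoyl]oxazolidin-2-one, via sodium enolate 4 (not isolated)
Conditions: NaHMDS, THF, −78 °C; then MeI, −78 → −40 °C
Reagents that add atoms: iodomethane CI
Why: Evans asymmetric alkylation, in which the chelated Z enolate 4 should be methylated on the face opposite the benzyl group and so set the future C2 centre.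

Step 3
Reactants: 5 (S)-4-benzyl-3-[(S)-2-(furan-2-yl)propanoyl]oxazolidin-2-one
Product: 6 (R)-2-(furan-2-yl)propan-1-ol
Conditions: LiBH4, H2O (1 equiv), Et2O, 0 °C
Reagents that add atoms: none
Why: Reductive cleavage of the imide by LiBH4 should release the primary alcohol without epimerising the α-centre and return the auxiliary.

Step 4
Reactants: 6 (R)-2-(furan-2-yl)propan-1-ol
Product: 7 (R)-tert-butyl[2-(furan-2-yl)propoxy]dimethylsilane
Conditions: TBSCl, imidazole, DMF, 25 °C
Reagents that add atoms: tert-butyldimethylsilyl chloride CC(C)(C)[Si](C)(C)Cl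
Why: Standard silylation of a primary alcohol, which masks the future C1 oxygen.

Step 5
Reactants: 7 (R)-tert-butyl[2-(furan-2-yl)propoxy]dimethylsilane
Product: 9 {5-[(R)-1-(tert-butyldimethylsilyloxy)propan-2-yl]furan-2-yl}methanol, via 5-lithiofuran 8 (not isolated)
Conditions: n-BuLi, THF, −78 → 0 °C; then HCHO (cracked paraformaldehyde), −78 → 25 °C; H2O
Reagents that add atoms: formaldehyde C=O
Why: α-Lithiation of a 2-alkylfuran occurs at the free C5 position, and hydroxymethylation of 8 should install the carbon that becomes the C10 methyl.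

Step 6
Reactants: 9 {5-[(R)-1-(tert-butyldimethylsilyloxy)propan-2-yl]furan-2-yl}methanol
Product: 10 S-({5-[(R)-1-(tert-butyldimethylsilyloxy)propan-2-yl]furan-2-yl}methyl) ethanethioate
Conditions: PPh3, DIAD, AcSH, THF, 0 °C
Reagents that add atoms: thioacetic acid CC(=O)S
Why: Mitsunobu substitution of the primary furfuryl alcohol by a thioacid introduces the tether sulfur under neutral conditions.

**Fragment B (acid)**

Step 7
Reactants: 11 pent-4-en-1-ol; 12 tetradecanoyl chloride
Product: 13 pent-4-en-1-yl tetradecanoate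
Conditions: Et3N, DMAP (cat.), CH2Cl2, 0 → 25 °C
Reagents that add atoms: none
Why: Acylation of a primary alcohol by an acid chloride places the target's fatty ester at the outset, where it also protects O3.

Step 8
Reactants: 13 pent-4-en-1-yl tetradecanoate; 14 tert-butyl methacrylate
Product: 15 tert-butyl (E)-2-methyl-6-(tetradecanoyloxy)hex-2-enoate
Conditions: second-generation Grubbs catalyst (5 mol %), 14 (10 equiv), CH2Cl2, 40 °C
Reagents that add atoms: none
Why: Olefin cross-metathesis of a terminal alkene with a methacrylate should give the trisubstituted E enoate, the geometry that later places the C6 chain cis to the C11 methyl.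

Step 9
Reactants: 15 tert-butyl (E)-2-methyl-6-(tetradecanoyloxy)hex-2-enoate
Product: 16 (E)-2-methyl-6-(tetradecanoyloxy)hex-2-enoic acid
Conditions: TFA, CH2Cl2, 25 °C
Reagents that add atoms: none
Why: Acidolysis of the tert-butyl ester (loss of the tert-butyl cation as alkene) leaves the primary tetradecanoate untouched.

**Union and ring construction**

Step 10
Reactants: 10 S-({5-[(R)-1-(tert-butyldimethylsilyloxy)propan-2-yl]furan-2-yl}methyl) ethanethioate; 16 (E)-2-methyl-6-(tetradecanoyloxy)hex-2-enoic acid
Product: 18 S-furfuryl (E)-enethioate, via furfuryl thiol 17 (not isolated)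
Conditions: K2CO3 (cat.), degassed MeOH, 0 °C; AcOH, evaporate; then 16, DCC, DMAP (cat.), CH2Cl2, 0 → 25 °C
Reagents that add atoms: none
Why: Methanolysis of the thioacetate and Steglich thioesterification of the liberated thiol join diene and dienophile through the CH2–S–C(=O) tether.

Step 11
Reactants: 18 S-furfuryl (E)-enethioate
Product: 19 oxa-bridged tricyclic thiolactone adduct
Conditions: CH2Cl2 (0.05 M), 15 kbar, 25 °C; chromatographic separation of the two facial diastereomers, kept below 25 °C
Reagents that add atoms: none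
Why: Proposed new method: a thioester-tethered intramolecular furan Diels–Alder reaction, a concerted suprafacial [4π+2π] addition of the enethioate C11=C6 across furan carbons C10 and C7, whose closest known relatives are the N-furfuryl amide and the Lewis-acid-promoted furfuryl ketone tethers; a thioester should behave like those ketones (low LUMO, small rotamer penalty, long C–S bonds that relax the fused five-membered ring), and 15 kbar favours the volume-contracting adduct over cycloreversion. The new C6–C7 and C10–C11 bonds close the cyclohexene ring C6–C11 in the fused mode, the furan oxygen becoming the C7–O–C10 bridge and the tether the γ-thiolactone across C10–C11, with the regiochemistry dictated by the three-atom tether. That tether can only span the bridgehead C10 and the exo position of C11, so the acyl carbon (future C12) ends syn to the bridge oxygen (future 10-OH) and the C11 methyl endo. Suprafacial addition to the E dienophile carries the C6 chain cis to the C11 methyl, and the cis bridge fixes C7 and C10, which together give the relative configuration of C6, C10 and C11 of the target. The absolute sense is the choice of furan face relative to the (R)-C2 centre: the two facial adducts are diastereomers, 19 is expected to be modestly preferred (C2 methyl in the open sector between C6 and the bridge oxygen) and is separated, and the other should revert to 18 in warm toluene for recycling. No other alkene competes, because the remaining unsaturation of the target is introduced only after the ring is locked.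

Step 12
Reactants: 19 oxa-bridged tricyclic thiolactone adduct
Product: 21 oxa-bridged C12 alcohol, via saturated thiolactone 20 (not isolated)
Conditions: Raney Ni (W-2, excess), H2 (1 atm), EtOH/THF, 0 → 25 °C, then 50 °C
Reagents that add atoms: none
Why: Raney Ni should first saturate the strained C8=C9 alkene (which blocks cycloreversion) and then hydrogenolyse both C–S bonds (reductive desulfurization of a thioester), turning the tether CH2 into the C10 methyl and the acyl carbon into the C12 alcohol without touching a stereocentre.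

Step 13
Reactants: 21 oxa-bridged C12 alcohol
Product: 22 oxa-bridged C12 aldehyde
Conditions: Dess–Martin periodinane, NaHCO3, CH2Cl2, 0 → 25 °C
Reagents that add atoms: none
Why: Dess–Martin oxidation of the neopentyl primary alcohol gives an aldehyde that cannot enolise (C11 is quaternary) and cannot undergo retro-aldol cleavage (O10 is tied up in the bridge).

Step 14
Reactants: 22 oxa-bridged C12 aldehyde
Product: 23 oxa-bridged C11 vinyl compound
Conditions: Ph3PCH3Br, KHMDS, THF, 0 °C; then 22, 0 → 25 °C
Reagents that add atoms: methyltriphenylphosphonium bromide C[P+](c1ccccc1)(c1ccccc1)c1ccccc1.[Br-]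
Why: Wittig methylenation of the hindered aldehyde supplies C13, and the unstabilised ylide at 0 °C should spare the tetradecanoate.

**Fragment C (vinyl iodide)**

Step 15
Reactants: 24 prop-2-yn-1-ol
Product: 26 (E)-3-iodo-2-methylprop-2-en-1-ol, via alkenylalane 25 (not isolated)
Conditions: AlMe3 (3 equiv), Cp2ZrCl2 (0.25 equiv), CH2Cl2, 0 → 25 °C; then I2, THF, −30 → 0 °C
Reagents that add atoms: trimethylaluminium C[Al](C)C; iodine II
Why: Negishi zirconium-catalysed carboalumination adds methyl and aluminium syn across the alkyne, and iodinolysis with retention should give the E vinyl iodide (future 14E).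

Step 16
Reactants: 26 (E)-3-iodo-2-methylprop-2-en-1-ol
Product: 27 (E)-3-iodo-2-methylprop-2-enal
Conditions: MnO2, CH2Cl2, 25 °C
Reagents that add atoms: none
Why: Allylic oxidation with MnO2 stops at the enal and does not isomerise the alkene.

Step 17
Reactants: 28 geranyl chloride; 27 (E)-3-iodo-2-methylprop-2-enal
Product: 30 racemic (1E,5E)-1-iodo-2,6,10-trimethylundeca-1,5,9-trien-3-ol, via geranylbarium chloride 29 (not isolated)
Conditions: BaI2, lithium biphenylide (from Li and biphenyl), THF, 25 °C; 28, −78 °C; then 27, −78 °C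
Reagents that add atoms: none
Why: Allylic barium reagents add 1,2 to aldehydes at their unsubstituted α-carbon with retention of the E alkene at −78 °C, which should give the linear homoallylic alcohol (racemic at C16, corrected in steps 18 and 19).

Step 18
Reactants: 30 racemic (1E,5E)-1-iodo-2,6,10-trimethylundeca-1,5,9-trien-3-ol
Product: 31 (1E,5E)-1-iodo-2,6,10-trimethylundeca-1,5,9-trien-3-one
Conditions: Dess–Martin periodinane, NaHCO3, CH2Cl2, 0 °C
Reagents that add atoms: none
Why: Buffered Dess–Martin oxidation should give the enone without moving the β,γ-alkene into conjugation.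

Step 19
Reactants: 31 (1E,5E)-1-iodo-2,6,10-trimethylundeca-1,5,9-trien-3-one
Product: 32 (3R,1E,5E)-1-iodo-2,6,10-trimethylundeca-1,5,9-trien-3-ol
Conditions: (S)-2-methyl-CBS-oxazaborolidine (10 mol %), catecholborane, toluene, −78 °C
Reagents that add atoms: none
Why: Corey–Bakshi–Shibata reduction with the α-branched alkenyl group as the large substituent should deliver hydride to give the (R)-carbinol (C16), and catecholborane does not hydroborate the alkenes.

Step 20
Reactants: 32 (3R,1E,5E)-1-iodo-2,6,10-trimethylundeca-1,5,9-trien-3-ol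
Product: 33 tert-butyldimethylsilyl ether of 32
Conditions: TBSOTf, 2,6-lutidine, CH2Cl2, −78 °C
Reagents that add atoms: tert-butyldimethylsilyl trifluoromethanesulfonate CC(C)(C)[Si](C)(C)OS(=O)(=O)C(F)(F)F
Why: Silylation of the hindered secondary allylic alcohol protects O16 through the coupling and the later oxidation.

**Coupling and endgame**

Step 21
Reactants: 23 oxa-bridged C11 vinyl compound; 33 tert-butyldimethylsilyl ether of 32
Product: 35 coupled oxa-bridged bis-silyl ether, via B-alkyl-9-BBN 34 (not isolated)
Conditions: 9-BBN-H dimer, THF, 25 °C; then H2O, 33, Pd(dppf)Cl2 (10 mol %), AsPh3, Cs2CO3, DMF, 25 °C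
Reagents that add atoms: none
Why: Hydroboration of the vinyl group at its terminal carbon and B-alkyl Suzuki–Miyaura coupling with the E vinyl iodide should join C13 to C14 with retention of alkene geometry and no new stereocentre.

Step 22
Reactants: 35 coupled oxa-bridged bis-silyl ether
Product: 36 oxa-bridged C1 alcohol
Conditions: HF·pyridine, pyridine, THF, 0 °C
Reagents that add atoms: none
Why: Buffered fluoride desilylation should remove the primary silyl ether faster than the hindered secondary allylic one.

Step 23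
Reactants: 36 oxa-bridged C1 alcohol
Product: 38 16-O-tert-butyldimethylsilyl ether of the target, via bridged aldehyde 37 (not isolated)
Conditions: Dess–Martin periodinane, NaHCO3, CH2Cl2, 0 °C; then Et3N, 0 → 25 °C
Reagents that add atoms: none
Why: Oxidation gives the β-alkoxy aldehyde 37, whose enolate expels the strained C7–O bridge bond (E1cB, retro-oxa-Michael), which should release the 10-OH and the C2=C7 enal with the formyl group on the side of the more crowded C6 (2Z) and erase the auxiliary C2 centre.

Step 24
Reactants: 38 16-O-tert-butyldimethylsilyl ether of the target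
Product: 39 target
Conditions: HF·pyridine, THF, 0 → 25 °C
Reagents that add atoms: none
Why: Mildly acidic fluoride desilylation of the secondary allylic ether should spare the enal, the tertiary alcohol and the primary ester.

**Compound list**

1 | 2-(furan-2-yl)acetic acid | OC(=O)Cc1ccco1 | starting material
2 | (S)-4-benzyloxazolidin-2-one | O=C1OC[C@H](Cc2ccccc2)N1 | starting material
3 | (S)-4-benzyl-3-[2-(furan-2-yl)acetyl]oxazolidin-2-one | O=C(Cc1ccco1)N1[C@@H](Cc2ccccc2)COC1=O | intermediate
4 | sodium (Z)-enolate of 3 | [Na+].[O-]/C(=C\c1ccco1)N1[C@@H](Cc2ccccc2)COC1=O | intermediate (not isolated)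
5 | (S)-4-benzyl-3-[(S)-2-(furan-2-yl)propanoyl]oxazolidin-2-one | C[C@H](C(=O)N1[C@@H](Cc2ccccc2)COC1=O)c1ccco1 | intermediate
6 | (R)-2-(furan-2-yl)propan-1-ol | C[C@H](CO)c1ccco1 | intermediate
7 | (R)-tert-butyl[2-(furan-2-yl)propoxy]dimethylsilane | C[C@H](CO[Si](C)(C)C(C)(C)C)c1ccco1 | intermediate
8 | 5-lithio derivative of 7 | C[C@H](CO[Si](C)(C)C(C)(C)C)c1ccc([Li])o1 | intermediate (not isolated)
9 | {5-[(R)-1-(tert-butyldimethylsilyloxy)propan-2-yl]furan-2-yl}methanol | C[C@H](CO[Si](C)(C)C(C)(C)C)c1ccc(CO)o1 | intermediate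
10 | S-({5-[(R)-1-(tert-butyldimethylsilyloxy)propan-2-yl]furan-2-yl}methyl) ethanethioate | C[C@H](CO[Si](C)(C)C(C)(C)C)c1ccc(CSC(C)=O)o1 | intermediate
11 | pent-4-en-1-ol | OCCCC=C | starting material
12 | tetradecanoyl chloride | CCCCCCCCCCCCCC(Cl)=O | starting material
13 | pent-4-en-1-yl tetradecanoate | CCCCCCCCCCCCCC(=O)OCCCC=C | intermediate
14 | tert-butyl methacrylate | CC(=C)C(=O)OC(C)(C)C | starting material
15 | tert-butyl (E)-2-methyl-6-(tetradecanoyloxy)hex-2-enoate | CCCCCCCCCCCCCC(=O)OCCC/C=C(\C)C(=O)OC(C)(C)C | intermediate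
16 | (E)-2-methyl-6-(tetradecanoyloxy)hex-2-enoic acid | CCCCCCCCCCCCCC(=O)OCCC/C=C(\C)C(O)=O | intermediate
17 | {5-[(R)-1-(tert-butyldimethylsilyloxy)propan-2-yl]furan-2-yl}methanethiol | C[C@H](CO[Si](C)(C)C(C)(C)C)c1ccc(CS)o1 | intermediate (not isolated)
18 | S-({5-[(R)-1-(tert-butyldimethylsilyloxy)propan-2-yl]furan-2-yl}methyl) (E)-2-methyl-6-(tetradecanoyloxy)hex-2-enethioate | CCCCCCCCCCCCCC(=O)OCCC/C=C(\C)C(=O)SCc1ccc([C@H](C)CO[Si](C)(C)C(C)(C)C)o1 | intermediate
19 | Diels–Alder adduct: 7-oxabicyclo[2.2.1]heptene (C7–O–C10 bridge, C8=C9) with a γ-thiolactone fused at C10–C11 (C10–CH2–S–C(=O)–C11, acyl carbon exo); C11 methyl endo; C6 3-(tetradecanoyloxy)propyl endo; C7 bears the (R)-1-(tert-butyldimethylsilyloxy)propan-2-yl group; C6, C10, C11 arranged as in the target | CCCCCCCCCCCCCC(=O)OCCC[C@H]1[C@@]2([C@H](C)CO[Si](C)(C)C(C)(C)C)C=C[C@]3(CSC(=O)[C@]13C)O2 | intermediate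
20 | 8,9-dihydro derivative of 19 (saturated thiolactone) | CCCCCCCCCCCCCC(=O)OCCC[C@H]1[C@@]2([C@H](C)CO[Si](C)(C)C(C)(C)C)CC[C@]3(CSC(=O)[C@]13C)O2 | intermediate (not isolated)
21 | oxa-bridged C12 alcohol: 7-oxabicyclo[2.2.1]heptane with bridgeheads C7 (bearing the (R)-1-silyloxypropan-2-yl group) and C10 (methyl); C11 with endo methyl and exo CH2OH; C6 with endo 3-(tetradecanoyloxy)propyl | CCCCCCCCCCCCCC(=O)OCCC[C@H]1[C@@]2([C@H](C)CO[Si](C)(C)C(C)(C)C)CC[C@](C)(O2)[C@]1(C)CO | intermediate
22 | oxa-bridged C12 aldehyde (CHO in place of CH2OH of 21) | CCCCCCCCCCCCCC(=O)OCCC[C@H]1[C@@]2([C@H](C)CO[Si](C)(C)C(C)(C)C)CC[C@](C)(O2)[C@]1(C)C=O | intermediate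
23 | oxa-bridged C11 vinyl compound (CH=CH2 in place of CHO of 22) | CCCCCCCCCCCCCC(=O)OCCC[C@H]1[C@@]2([C@H](C)CO[Si](C)(C)C(C)(C)C)CC[C@](C)(O2)[C@]1(C)C=C | intermediate
24 | prop-2-yn-1-ol | OCC#C | starting material
25 | (E)-alkenylalane, dimethylaluminium alkoxide of 3-(dimethylalumanyl)-2-methylprop-2-en-1-ol | C[Al](C)/C=C(\C)CO[Al](C)C | intermediate (not isolated)
26 | (E)-3-iodo-2-methylprop-2-en-1-ol | I/C=C(\C)CO | intermediate
27 | (E)-3-iodo-2-methylprop-2-enal | I/C=C(\C)C=O | intermediate
28 | geranyl chloride, (E)-1-chloro-3,7-dimethylocta-2,6-diene | ClC/C=C(\C)CCC=C(C)C | starting material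
29 | geranylbarium chloride | Cl[Ba]C/C=C(\C)CCC=C(C)C | intermediate (not isolated)
30 | racemic (1E,5E)-1-iodo-2,6,10-trimethylundeca-1,5,9-trien-3-ol | I/C=C(\C)C(O)C/C=C(\C)CCC=C(C)C | intermediate
31 | (1E,5E)-1-iodo-2,6,10-trimethylundeca-1,5,9-trien-3-one | I/C=C(\C)C(=O)C/C=C(\C)CCC=C(C)C | intermediate
32 | (3R,1E,5E)-1-iodo-2,6,10-trimethylundeca-1,5,9-trien-3-ol | I/C=C(\C)[C@H](O)C/C=C(\C)CCC=C(C)C | intermediate
33 | tert-butyl{[(3R,1E,5E)-1-iodo-2,6,10-trimethylundeca-1,5,9-trien-3-yl]oxy}dimethylsilane | I/C=C(\C)[C@H](O[Si](C)(C)C(C)(C)C)C/C=C(\C)CCC=C(C)C | intermediate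
34 | B-alkyl-9-BBN from 23 (boron on C13) | CCCCCCCCCCCCCC(=O)OCCC[C@H]1[C@@]2([C@H](C)CO[Si](C)(C)C(C)(C)C)CC[C@](C)(O2)[C@]1(C)CCB3C4CCCC3CCC4 | intermediate (not isolated)
35 | coupled product: 7,10-oxa-bridged 2,7-dihydro skeleton of the target with complete C12–C24 chain, 1-O- and 16-O-tert-butyldimethylsilyl ethers, 3-O-tetradecanoate | CCCCCCCCCCCCCC(=O)OCCC[C@H]1[C@@]2([C@H](C)CO[Si](C)(C)C(C)(C)C)CC[C@](C)(O2)[C@]1(C)CC/C=C(\C)[C@H](O[Si](C)(C)C(C)(C)C)C/C=C(\C)CCC=C(C)C | intermediate
36 | oxa-bridged C1 alcohol (35 without the primary silyl group) | CCCCCCCCCCCCCC(=O)OCCC[C@H]1[C@@]2([C@H](C)CO)CC[C@](C)(O2)[C@]1(C)CC/C=C(\C)[C@H](O[Si](C)(C)C(C)(C)C)C/C=C(\C)CCC=C(C)C | intermediate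
37 | oxa-bridged C1 aldehyde (β-alkoxy aldehyde) | CCCCCCCCCCCCCC(=O)OCCC[C@H]1[C@@]2([C@H](C)C=O)CC[C@](C)(O2)[C@]1(C)CC/C=C(\C)[C@H](O[Si](C)(C)C(C)(C)C)C/C=C(\C)CCC=C(C)C | intermediate (not isolated)
38 | 16-O-tert-butyldimethylsilyl ether of the target | CCCCCCCCCCCCCC(=O)OCCC[C@H]1/C(=C(/C)C=O)CC[C@](C)(O)[C@]1(C)CC/C=C(\C)[C@H](O[Si](C)(C)C(C)(C)C)C/C=C(\C)CCC=C(C)C | intermediate
39 | CNP0171467.2 | CCCCCCCCCCCCCC(=O)OCCC[C@H]1/C(=C(/C)C=O)CC[C@](C)(O)[C@]1(C)CC/C=C(\C)[C@H](O)C/C=C(\C)CCC=C(C)C | target

**Totals**

Total step count: 24.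
Longest linear sequence: 15 steps (steps 1–6, 10–14, 21–24).

**Steps most likely to fail**

1. Step 11 (proposed new method). What may go wrong: cycloreversion outrunning cycloaddition for the α,β-disubstituted dienophile, so that the equilibrium stays on the side of 18, and weak discrimination between the two furan faces. Fallback with known chemistry, setting out from 9 and 16 and coming back to the route at 21: the sulfur tether is replaced by the nitrogen tether of the classical intramolecular furan Diels–Alder reaction. Alcohol 9 would be converted (DPPA, DBU, toluene) into the furfuryl azide F1. Staudinger reduction (PPh3, wet THF) would give the furfurylamine F2, and coupling with 16 (EDC, HOBt) the secondary enamide F3. Boc2O with DMAP would give the N-Boc enamide F4, whose carbamate acts as a removable steric buttress. Heating (toluene, 80 °C) should give the exo-fused N-Boc lactam adduct F5 with the same relative configuration, and diimide its dihydro derivative F6. NaBH4 (EtOH, 0 °C) should open the activated lactam to the Boc-amino alcohol F7. TMSOTf with 2,6-lutidine, then MeOH, would free the amino alcohol F8. Deaminative reduction of this primary amine with an anomeric amide reagent (N-benzyloxy-N-pivaloyloxy-4-(trifluoromethyl)benzamide, MeCN, 45 °C) would deliver 21.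

2. Step 12. What may go wrong: cycloreversion of 19 on the warm nickel surface before the alkene is saturated, or decarbonylation and over-reduction during the acyl C–S hydrogenolysis. Fallback, setting out from 19 and coming back at 21: the three events are separated. Diimide (dipotassium azodicarboxylate, AcOH, MeOH, 0 °C) would give 20. Fukuyama reduction (Et3SiH, palladium on carbon, acetone, 25 °C) would cleave only the acyl–sulfur bond and give the mercapto aldehyde F9. Raney Ni at 20 °C would then remove the sulfur and reduce the aldehyde to 21.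

3. Step 23. What may go wrong: poor control of the C2=C7 geometry in the elimination, or base-induced dienolisation through H6 during a slow equilibration. Fallback, setting out from 36 and coming back at 38: the geometry is set photochemically instead of in the elimination. Oxidation and elimination are run as before with the shortest possible exposure to base. Any (2E)-enal F10 is separated and irradiated (350 nm, benzene, 20 °C) to a photostationary mixture. 38 is collected from it and F10 is returned to the irradiation.

**Further compounds**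

F1 | step 11 | tert-butyl{(R)-2-[5-(azidomethyl)furan-2-yl]propoxy}dimethylsilane | C[C@H](CO[Si](C)(C)C(C)(C)C)c1ccc(CN=[N+]=[N-])o1
F2 | step 11 | {5-[(R)-1-(tert-butyldimethylsilyloxy)propan-2-yl]furan-2-yl}methanamine | C[C@H](CO[Si](C)(C)C(C)(C)C)c1ccc(CN)o1
F3 | step 11 | (E)-N-({5-[(R)-1-(tert-butyldimethylsilyloxy)propan-2-yl]furan-2-yl}methyl)-2-methyl-6-(tetradecanoyloxy)hex-2-enamide | CCCCCCCCCCCCCC(=O)OCCC/C=C(\C)C(=O)NCc1ccc([C@H](C)CO[Si](C)(C)C(C)(C)C)o1
F4 | step 11 | N-tert-butoxycarbonyl derivative of F3 | CCCCCCCCCCCCCC(=O)OCCC/C=C(\C)C(=O)N(Cc1ccc([C@H](C)CO[Si](C)(C)C(C)(C)C)o1)C(=O)OC(C)(C)C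
F5 | step 11 | exo-fused N-Boc γ-lactam analogue of 19 (N-Boc in place of S) | CCCCCCCCCCCCCC(=O)OCCC[C@H]1[C@@]2([C@H](C)CO[Si](C)(C)C(C)(C)C)C=C[C@]3(CN(C(=O)OC(C)(C)C)C(=O)[C@]13C)O2
F6 | step 11 | 8,9-dihydro derivative of F5 | CCCCCCCCCCCCCC(=O)OCCC[C@H]1[C@@]2([C@H](C)CO[Si](C)(C)C(C)(C)C)CC[C@]3(CN(C(=O)OC(C)(C)C)C(=O)[C@]13C)O2
F7 | step 11 | ring-opened Boc-amino alcohol (C10–CH2NHBoc, C11–CH2OH) | CCCCCCCCCCCCCC(=O)OCCC[C@H]1[C@@]2([C@H](C)CO[Si](C)(C)C(C)(C)C)CC[C@](CNC(=O)OC(C)(C)C)(O2)[C@]1(C)CO
F8 | step 11 | amino alcohol (C10–CH2NH2, C11–CH2OH) | CCCCCCCCCCCCCC(=O)OCCC[C@H]1[C@@]2([C@H](C)CO[Si](C)(C)C(C)(C)C)CC[C@](CN)(O2)[C@]1(C)CO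
F9 | step 12 | mercapto aldehyde (C10–CH2SH, C11–CHO) | CCCCCCCCCCCCCC(=O)OCCC[C@H]1[C@@]2([C@H](C)CO[Si](C)(C)C(C)(C)C)CC[C@](CS)(O2)[C@]1(C)C=O
F10 | step 23 | (2E)-isomer of 38 | CCCCCCCCCCCCCC(=O)OCCC[C@H]1/C(=C(\C)C=O)CC[C@](C)(O)[C@]1(C)CC/C=C(\C)[C@H](O[Si](C)(C)C(C)(C)C)C/C=C(\C)CCC=C(C)C
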